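Atom numbering used throughout (guaiane): five-membered ring C1 (sp2, ring fusion)–C2–C3–C4 (bearing C15)–C5 (H, ring fusion); seven-membered ring C5–C6–C7 (bearing C11)–C8 (O)–C9–C10 (bearing C14)=C1.

## Analysis of the target

The target is a guaiane-type hydroazulene: a cyclopentane (C1–C5) and a cycloheptene (C5–C10, C1) share the C1–C5 bond, with the tetrasubstituted C1=C10 olefin at the fusion. C4 and C10 carry methyl groups, C7 a 2-hydroxypropan-2-yl group (C11), and the C8 oxygen an (E)-p-coumaroyl ester. The four stereocentres are 4S,5S,7S,8S: H4, H5 and H7 lie on one face and H8 on the other, so the C4 methyl is trans to H5 (cis to C6) and the C7 carbinol is trans to the C8 acyloxy group. C4/C5 and C7/C8 are adjacent pairs, but the pairs communicate only through the C6 methylene of a flexible seven-membered ring, so the C5/C7 relation needs an explicit control element. The coumarate (free phenol, Michael acceptor, reducible olefin) cannot survive organometallic or hydrogenation steps and must come last; the tertiary alcohol can dehydrate, and the tetrasubstituted olefin can migrate under acid. The difficulty is a seven-membered ring with a positionally fixed tetrasubstituted olefin, two adjacent functionalised stereocentres on its far side and a remote ring-fusion centre. The strategy rests on C5, which is bonded both to C4 (carrying the one-carbon branch C15) and to the array C5–C6–C7. Reading C4–C15 as a former alkyne and C6=C7 as an olefin that has moved from C5=C6 makes C4–C5 the bond of an Alder-ene cycloisomerisation of the 1,6-enyne C15≡C4–C3–C2–C1–C5=C6, with hydrogen passing from C7 to C15. The only stereocentre that must then be bought is C8, which maps onto C2 of L-malic acid.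

## Retrosynthetic reasoning

The aryl silyl ether of 31 is removed last to give 32, and the C8–O acyl bond of 31 is cut to diol 26 and protected acid 29 (from 27). The ester goes on last because nothing earlier tolerates a cinnamate; only the secondary hydroxyl of 26 can be acylated, so no protection of the tertiary one is needed.

The two C11–methyl bonds of 26 are cut to the methyl ester 25. An ester at C7 is wanted earlier in any case: it acidifies H7 and conjugates the olefin that the key step produces.

The C7–H and C6–H bonds of 25 are cut to the enoate 24, whose allylic C8 hydroxyl can deliver hydrogen to its own face and so set C7 trans to the C8 oxygen. The C8 silyl ether (23) and the C4–H/C15–H bonds are then cut to the exocyclic methylene of 22, where the H5 face of the cyclopentane is the open one.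

The key cut is C4–C5 in 22, with H returned from C15 to C7 and the olefin returned to C5=C6, giving the monocyclic enyne 21. Cutting here rather than in the seven-membered ring removes a ring and a stereocentre in one isomerisation that needs no reagent, and leaves a cycloheptadiene whose substitution is set by ring chemistry. The forward reaction has to bond C4 to C5 on the face anti to the C7 and C8 substituents, and the required syn hydrogen at C7 ties that face to the C7 configuration. Hence 21 must carry the ester cis to the silyloxy group.

The C7–H bond of 21 is cut to the extended enolate of the conjugated ester 19 (from 18 by removal of the alkyne silyl group); kinetic α-protonation anti to the silyloxy group gives the cis relation. The ester carbon of 18 is cut to the enol triflate 17 and this to ketone 15, in which only the C6 side is kinetically enolisable.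

The C5–C6 bond of 15 is cut and the C10–O bond re-formed, giving the 2-methylidene-5-alkenyloxolane 14. The forward Claisen rearrangement builds the seven-membered ring and places the tetrasubstituted olefin exactly between the carbon that carried the methyl group and the one that carried the butynyl chain. 14 comes from lactone 13 by carbonyl methylenation.

Lactone 13 (through 12) is cut at the C10–C1 bond and the lactone C–O bond, giving methyl ketone 8 and the alkenyl bromide 4. Ketone 8 comes from 5 through the dioxolanone acid 6, which differentiates the two carboxyls of malic acid; 4 comes from 1 and 2 by one propargylic alkylation.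

## Alternatives that were turned down

Alternative 1: closing the seven-membered ring by an intramolecular carbonyl-ene reaction. The cut is C7–C8: alcohol A2 is traced to aldehyde A1, in which the C8 aldehyde hangs on C10 and a prenyl group is attached through C6. In the forward sense Me2AlCl would promote ene reaction of the aldehyde with the trisubstituted olefin, giving the C8 hydroxyl trans to a C7 isopropenyl group. In its favour, C7 and C8 are set together in the native trans relation, and A2 is only a Markovnikov hydration and an acylation away from the target; this endgame is shorter than the two hydrogenations and the Grignard addition of the chosen route. Against it, a seven-membered ene closure has a much less favourable transition state than the familiar six-membered case. The aldehyde of A1 is β,γ to the electron-rich C1=C10 olefin, which under a Lewis acid can conjugate or attack the carbonyl in Prins fashion instead of the prenyl group. Induction from C5 to C7/C8 runs 1,3 across the ring being formed, with nothing to anchor it. A1 also needs a tetrasubstituted exocyclic olefin of defined geometry (CH2CHO cis to C5), for which no simple stereocontrolled construction is evident. The chosen strategy defines that olefin by a ring-expanding rearrangement and relays C5 from C7/C8 through a mechanistic requirement rather than a conformational preference.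

Alternative 2: forming both rings by a dienyne metathesis cascade. The cut is through both ring olefins, C2=C3 and C1=C10, taking diene A4 back to the open-chain dienyne A3 (ethynyl and but-3-en-2-yl on C5, isopropenyl terminus at C10). Forward, second-generation Grubbs catalyst under ethylene would load on the vinyl group, close the five-membered ring onto the alkyne and let the resulting vinylcarbene close the seven-membered ring onto the isopropenyl group. It is the most convergent ring construction of all four and needs no redox adjustment at C7 or C11 afterwards; on these points it is stronger than the chosen route. Against it, the second closure must form a tetrasubstituted olefin in a seven-membered ring from a hindered vinylcarbene and a 1,1-disubstituted olefin. The catalyst must also initiate at the right olefin, or other ring sizes result. The product is a conjugated diene from which only C2=C3 may be hydrogenated, with 1,4-addition and over-reduction as competitors. All four stereocentres would have to be built first in acyclic material, which costs many steps. The chosen route buys one stereocentre from the chiral pool and sets the other three by substrate control on rings.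

Alternative 3: nickel-mediated alkylative cyclisation of an ynal. The cuts are C1–C2 and C10–CH3: cyclopentanol A6 is traced to alkynal A5. Forward, Ni(cod)2 with Me2Zn would join the aldehyde carbon C2 to C1 and deliver methyl to C10 on the same side of the alkyne. In its favour, the geometry of the tetrasubstituted olefin follows from syn addition; on this point it is as strong as the Claisen ring expansion and more general, and oxanickelacycle formation of five-membered rings is dependable. Against it, the step creates a C2 hydroxyl that the target lacks, and deoxygenating an allylic alcohol next to a tetrasubstituted olefin without transposition is delicate. The seven-membered ring is still open in A6 and would need a ring-closing metathesis between a vinyl group and a hindered 1,1-disubstituted olefin, followed by the same directed C6=C7 hydrogenation the chosen route uses. C4, C5 and C8 must be made in acyclic material with two orthogonal silyl ethers. It therefore reaches the same late intermediate type by a longer path, whereas the chosen route forms the five-membered ring and C5 in one isomerisation of a substrate whose C8 stereocentre comes from malic acid.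

Key step: step 12

Remark on the chemistry: compounds 11 to 14 are carried as mixtures of the two epimers at the quaternary oxolane carbon; this carbon becomes the sp2 centre C10 in step 7, so both converge.

## Route

Step 1
Reactants: 1 1-(trimethylsilyl)propyne; 2 2,3-dibromopropene
Product: 4 2-bromo-6-(trimethylsilyl)hex-1-en-5-yne, via 3-lithio-1-(trimethylsilyl)propyne 3 (not isolated)
Conditions: n-BuLi, THF, −78 °C; then 2, −78 °C to rt
Reagents that add atoms: none
Why: Propargylic lithiation of a silyl-capped propyne and alkylation by an allylic bromide; the silyl group directs alkylation to the propargylic rather than the allenic terminus, and SN2 and SN2' attack on the symmetric 2-bromoallyl unit give the same product.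

Step 2
Reactants: 5 L-malic acid
Product: 6 (S)-2-(2,2-dimethyl-5-oxo-1,3-dioxolan-4-yl)acetic acid
Conditions: 2,2-dimethoxypropane, TsOH (cat.), rt
Reagents that add atoms: 2,2-dimethoxypropane, COC(C)(C)OC
Why: Acetonide formation ties the α-hydroxy acid into a five-membered dioxolanone and leaves the distal carboxyl free; the stereocentre (future C8) is not touched.

Step 3
Reactants: 6 (S)-2-(2,2-dimethyl-5-oxo-1,3-dioxolan-4-yl)acetic acid
Product: 8 (S)-2,2-dimethyl-5-(2-oxopropyl)-1,3-dioxolan-4-one, via acid chloride 7 (not isolated)
Conditions: (COCl)2, DMF (cat.), CH2Cl2, 0 °C to rt; then Me2CuLi (from MeLi and CuI), Et2O–THF, −78 °C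
Reagents that add atoms: lithium dimethylcuprate, [Li+].C[Cu-]C
Why: Acid chloride formation followed by acyl substitution with a dialkylcuprate, which stops at the ketone and does not touch the ester-like dioxolanone at −78 °C.

Step 4
Reactants: 4 2-bromo-6-(trimethylsilyl)hex-1-en-5-yne; 8 (S)-2,2-dimethyl-5-(2-oxopropyl)-1,3-dioxolan-4-one
Product: 12 (3S)-3-hydroxy-5-methyl-5-[6-(trimethylsilyl)hex-1-en-5-yn-2-yl]oxolan-2-one, via vinyllithium 9 (not isolated), via vinylcerium dichloride 10 (not isolated), via open-chain alkoxide 11 (not isolated)
Conditions: 4, t-BuLi (2 equiv), Et2O, −78 °C; CeCl3, THF, −78 °C; then 8, −78 °C to rt; aq NH4Cl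
Reagents that add atoms: none
Why: Bromine–lithium exchange, transmetalation to the weakly basic organocerium and 1,2-addition to the methyl ketone, which is faster than attack on the dioxolanone and avoids enolisation or β-elimination; the tertiary alkoxide then closes onto the activated dioxolanone carbonyl (5-exo-trig translactonisation, acetone expelled). The quaternary carbon forms without control, which does not matter (see remark); the vinyllithium is kept at −78 °C to prevent carbolithiation of the silylalkyne.

Step 5
Reactants: 12 (3S)-3-hydroxy-5-methyl-5-[6-(trimethylsilyl)hex-1-en-5-yn-2-yl]oxolan-2-one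
Product: 13 (3S)-5-methyl-3-(triethylsilyloxy)-5-[6-(trimethylsilyl)hex-1-en-5-yn-2-yl]oxolan-2-one
Conditions: TESCl, imidazole, DMF, 0 °C to rt
Reagents that add atoms: chlorotriethylsilane, CC[Si](Cl)(CC)CC
Why: Standard silylation of a secondary α-hydroxy lactone; the triethylsilyl ether is later removable without base.

Step 6
Reactants: 13 (3S)-5-methyl-3-(triethylsilyloxy)-5-[6-(trimethylsilyl)hex-1-en-5-yn-2-yl]oxolan-2-one
Product: 14 (3S)-5-methyl-2-methylidene-3-(triethylsilyloxy)-5-[6-(trimethylsilyl)hex-1-en-5-yn-2-yl]oxolane
Conditions: Tebbe reagent Cp2Ti(μ-Cl)(μ-CH2)AlMe2 (1.2 equiv), pyridine, THF–toluene, −40 to 0 °C; aq NaOH work-up, Et3N-deactivated silica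
Reagents that add atoms: Tebbe reagent, C[Al-]1(C)C[Ti]([Cl+]1)(C1C=CC=C1)C1C=CC=C1
Why: Tebbe methylenation of the lactone carbonyl gives the exocyclic enol ether; with little excess reagent at low temperature, carbonyl capture of Cp2Ti=CH2 should outpace metallacycle formation with the 1,1-disubstituted olefin or the silyl-capped alkyne.

Step 7
Reactants: 14 (3S)-5-methyl-2-methylidene-3-(triethylsilyloxy)-5-[6-(trimethylsilyl)hex-1-en-5-yn-2-yl]oxolane
Product: 15 (2S)-4-methyl-2-(triethylsilyloxy)-5-[4-(trimethylsilyl)but-3-yn-1-yl]cyclohept-4-en-1-one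
Conditions: toluene, silylated sealed tube, 170 °C
Reagents that add atoms: none
Why: Claisen rearrangement of the allyl vinyl ether embedded in the 2-methylidene-5-alkenyloxolane: the exocyclic methylene (C6) bonds to the alkenyl terminus (C5) and the C10–O bond breaks, so the ring expands to the cyclohept-4-enone with the tetrasubstituted C10=C1 olefin in the only possible position. Both epimers of 14 converge through a boat-like transition state, and the C8 centre is not involved.

Step 8
Reactants: 15 (2S)-4-methyl-2-(triethylsilyloxy)-5-[4-(trimethylsilyl)but-3-yn-1-yl]cyclohept-4-en-1-one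
Product: 17 (7S)-5-methyl-7-(triethylsilyloxy)-4-[4-(trimethylsilyl)but-3-yn-1-yl]cyclohepta-1,4-dien-1-yl trifluoromethanesulfonate, via potassium enolate 16 (not isolated)
Conditions: KN(SiMe3)2, THF, −78 °C; then PhNTf2, −78 to 0 °C
Reagents that add atoms: N-phenylbis(trifluoromethanesulfonimide), O=S(=O)(N(c1ccccc1)S(=O)(=O)C(F)(F)F)C(F)(F)F
Why: Kinetic enolisation takes the C6 methylene rather than the silyloxy-bearing C8 methine, so C8 is not epimerised; O-sulfonylation gives the C6=C7 enol triflate.

Step 9
Reactants: 17 (7S)-5-methyl-7-(triethylsilyloxy)-4-[4-(trimethylsilyl)but-3-yn-1-yl]cyclohepta-1,4-dien-1-yl trifluoromethanesulfonate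
Product: 18 methyl (7S)-5-methyl-7-(triethylsilyloxy)-4-[4-(trimethylsilyl)but-3-yn-1-yl]cyclohepta-1,4-diene-1-carboxylate
Conditions: Pd(OAc)2 (5 mol %), PPh3, CO (1 atm), MeOH, Et3N, DMF, rt to 40 °C
Reagents that add atoms: carbon monoxide, [C-]#[O+]; methanol, CO
Why: Palladium-catalysed alkoxycarbonylation of an enol triflate (oxidative addition, CO insertion, methanolysis); the alkyne is still silyl-capped and cannot couple.

Step 10
Reactants: 18 methyl (7S)-5-methyl-7-(triethylsilyloxy)-4-[4-(trimethylsilyl)but-3-yn-1-yl]cyclohepta-1,4-diene-1-carboxylate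
Product: 19 methyl (7S)-4-(but-3-yn-1-yl)-5-methyl-7-(triethylsilyloxy)cyclohepta-1,4-diene-1-carboxylate
Conditions: AgNO3 (10 mol %), acetone–H2O–CH2Cl2, rt
Reagents that add atoms: none
Why: Silver-catalysed protodesilylation of an alkynylsilane through the silver acetylide; the neutral medium spares the silyl ether and avoids base-induced migration of the enoate olefin.

Step 11
Reactants: 19 methyl (7S)-4-(but-3-yn-1-yl)-5-methyl-7-(triethylsilyloxy)cyclohepta-1,4-diene-1-carboxylate
Product: 21 methyl (1R,7S)-4-(but-3-yn-1-yl)-5-methyl-7-(triethylsilyloxy)cyclohepta-2,4-diene-1-carboxylate, via dilithium acetylide-trienolate 20 (not isolated)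
Conditions: LiN(i-Pr)2 (2.3 equiv), THF–DMPU, −78 °C; then AcOH (excess) in THF, −78 °C
Reagents that add atoms: none
Why: Deconjugative protonation: the base removes the doubly allylic γ-hydrogen at C5 (and the alkyne hydrogen), and the extended enolate is protonated kinetically at the α-carbon C7, which creates the C10=C1–C5=C6 diene. The proton should enter anti to the neighbouring silyloxy group, leaving the ester cis to it; the cold acidic quench prevents loss of silyloxide.

Step 12
Reactants: 21 methyl (1R,7S)-4-(but-3-yn-1-yl)-5-methyl-7-(triethylsilyloxy)cyclohepta-2,4-diene-1-carboxylate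
Product: 22 methyl (5S,8S)-8-(triethylsilyloxy)-12,13-dinorguaia-1(10),4(15),6-trien-11-oate
Conditions: Pd(OAc)2 (5 mol %), N,N'-bis(benzylidene)ethane-1,2-diamine (5 mol %), benzene, 60 °C
Reagents that add atoms: none
Why: Palladium diacetate with the bis(imine) ligand engages the 1,6-enyne made of C15≡C4 and the ring C5=C6 bond; whether this is described as hydropalladation of the alkyne (H to C15, Pd to C4) followed by insertion or as oxidative coupling to a palladacyclopentene, C4 adds syn across C5=C6, bonding to C5 and leaving palladium on C6. The cyclopentane closes in the 5-exo mode; the 6-endo path through C6 would give a π-allyl but is disfavoured by the two-carbon tether. Syn β-hydride elimination of H7 then moves the ring olefin to C6=C7, conjugated with the ester, and frees the catalyst; this is the Alder-ene cycloisomerisation of 1,6-enynes to 1,4-dienes, known with cycloalkenyl ene partners. The one new stereocentre is C5: palladium on C6 needs a syn hydrogen on C7, so productive bond formation must occur on the face carrying H7, which in 21 is also the face anti to the cis ester and silyloxy groups; steric and mechanistic demands coincide and H5 ends up cis to the C8 oxygen. The step needs attack at C5 rather than C6 (tether), elimination only toward C7 (H5 is anti to palladium, H7 is the only syn β-hydrogen and is activated by the ester) and no scrambling of the skipped ester (neutral medium, no base).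

Step 13
Reactants: 22 methyl (5S,8S)-8-(triethylsilyloxy)-12,13-dinorguaia-1(10),4(15),6-trien-11-oate
Product: 23 methyl (4S,5R,8S)-8-(triethylsilyloxy)-12,13-dinorguaia-1(10),6-dien-11-oate
Conditions: RhCl(PPh3)3 (5 mol %), H2 (1 atm), benzene–EtOH, rt
Reagents that add atoms: none
Why: Homogeneous hydrogenation with RhCl(PPh3)3 reduces only the unhindered exocyclic methylene, not the trisubstituted enoate or the tetrasubstituted olefin. Hydrogen should add to C4 from the side of H5, the other face being covered by C6 and the seven-membered ring, giving H4 cis to H5 (the C5 descriptor changes only because priorities change).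

Step 14
Reactants: 23 methyl (4S,5R,8S)-8-(triethylsilyloxy)-12,13-dinorguaia-1(10),6-dien-11-oate
Product: 24 methyl (4S,5R,8S)-8-hydroxy-12,13-dinorguaia-1(10),6-dien-11-oate
Conditions: HF·pyridine, THF–pyridine, 0 °C to rt
Reagents that add atoms: none
Why: Cleavage of the triethylsilyl ether under non-basic conditions, which avoids deprotonation at the γ-position C5 of the enoate.

Step 15
Reactants: 24 methyl (4S,5R,8S)-8-hydroxy-12,13-dinorguaia-1(10),6-dien-11-oate
Product: 25 methyl (4S,5S,7S,8S)-8-hydroxy-12,13-dinorguai-1(10)-en-11-oate
Conditions: [Ir(cod)(PCy3)(py)]PF6 (2–5 mol %), H2 (1 atm), CH2Cl2, 0 °C to rt, stopped after one equivalent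
Reagents that add atoms: none
Why: Hydroxyl-directed hydrogenation: the allylic C8 hydroxyl binds iridium and hydrogen is delivered to the C6=C7 face it occupies, placing H7 cis to the hydroxyl and the ester trans to it. The allylic trisubstituted olefin should react before the more remote tetrasubstituted C1=C10.

Step 16
Reactants: 25 methyl (4S,5S,7S,8S)-8-hydroxy-12,13-dinorguai-1(10)-en-11-oate
Product: 26 (4S,5S,7S,8S)-guai-1(10)-ene-8,11-diol
Conditions: MeMgBr (5 equiv), CeCl3, THF, −78 to 0 °C
Reagents that add atoms: methylmagnesium bromide, C[Mg]Br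
Why: Double addition of a methyl organometallic to the ester gives the tertiary carbinol; the cerium reagent suppresses enolisation at C7 and retro-aldol cleavage of the β-alkoxide.

Step 17
Reactants: 27 p-coumaric acid
Product: 29 (E)-3-[4-(tert-butyldimethylsilyloxy)phenyl]prop-2-enoic acid, via bis-silylated acid 28 (not isolated)
Conditions: TBSCl (2.4 equiv), imidazole, DMF, rt; then AcOH–THF–H2O, rt
Reagents that add atoms: tert-butyldimethylsilyl chloride, CC(C)(C)[Si](C)(C)Cl
Why: Exhaustive silylation followed by selective hydrolysis of the labile silyl ester leaves the aryl silyl ether in place.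

Step 18
Reactants: 26 (4S,5S,7S,8S)-guai-1(10)-ene-8,11-diol; 29 (E)-3-[4-(tert-butyldimethylsilyloxy)phenyl]prop-2-enoic acid
Product: 31 (4S,5S,7S,8S)-11-hydroxyguai-1(10)-en-8-yl (E)-3-[4-(tert-butyldimethylsilyloxy)phenyl]prop-2-enoate, via mixed anhydride 30 (not isolated)
Conditions: 29, 2,4,6-trichlorobenzoyl chloride, Et3N, THF, rt; then 26, DMAP, toluene, rt to 50 °C
Reagents that add atoms: none
Why: Yamaguchi esterification acylates the hindered secondary C8 hydroxyl; the tertiary C11 hydroxyl does not react, and the masked phenol cannot oligomerise.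

Step 19
Reactants: 31 (4S,5S,7S,8S)-11-hydroxyguai-1(10)-en-8-yl (E)-3-[4-(tert-butyldimethylsilyloxy)phenyl]prop-2-enoate
Product: 32 (4S,5S,7S,8S)-11-hydroxyguai-1(10)-en-8-yl (E)-3-(4-hydroxyphenyl)prop-2-enoate, CNP0403230.1
Conditions: Bu4NF, AcOH, THF, 0 °C
Reagents that add atoms: none
Why: Fluoride cleaves the aryl silyl ether; acetic acid buffers the phenoxide so that the cinnamate neither cleaves nor migrates to the tertiary hydroxyl.

## Compound list

1 | 1-(trimethylsilyl)propyne | CC#C[Si](C)(C)C | starting material
2 | 2,3-dibromopropene | C=C(Br)CBr | starting material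
3 | 3-lithio-1-(trimethylsilyl)propyne | [Li]CC#C[Si](C)(C)C | intermediate
4 | 2-bromo-6-(trimethylsilyl)hex-1-en-5-yne | C=C(Br)CCC#C[Si](C)(C)C | intermediate
5 | L-malic acid, (S)-2-hydroxybutanedioic acid | C([C@@H](C(=O)O)O)C(=O)O | starting material
6 | (S)-2-(2,2-dimethyl-5-oxo-1,3-dioxolan-4-yl)acetic acid | CC1(C)O[C@@H](CC(=O)O)C(=O)O1 | intermediate
7 | (S)-2-(2,2-dimethyl-5-oxo-1,3-dioxolan-4-yl)acetyl chloride | CC1(C)O[C@@H](CC(=O)Cl)C(=O)O1 | intermediate
8 | (S)-2,2-dimethyl-5-(2-oxopropyl)-1,3-dioxolan-4-one | CC1(C)O[C@@H](CC(C)=O)C(=O)O1 | intermediate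
9 | 2-lithio-6-(trimethylsilyl)hex-1-en-5-yne | [Li]C(=C)CCC#C[Si](C)(C)C | intermediate
10 | dichloro[6-(trimethylsilyl)hex-1-en-5-yn-2-yl]cerium | C=C([Ce](Cl)Cl)CCC#C[Si](C)(C)C | intermediate
11 | (5S)-5-[2-hydroxy-2-methyl-3-methylidene-7-(trimethylsilyl)hept-6-yn-1-yl]-2,2-dimethyl-1,3-dioxolan-4-one (as its metal alkoxide, both carbinol epimers) | CC1(C)O[C@@H](CC(C)(O)C(=C)CCC#C[Si](C)(C)C)C(=O)O1 | intermediate
12 | (3S)-3-hydroxy-5-methyl-5-[6-(trimethylsilyl)hex-1-en-5-yn-2-yl]oxolan-2-one (both C5 epimers) | CC1(C(=C)CCC#C[Si](C)(C)C)C[C@H](O)C(=O)O1 | intermediate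
13 | (3S)-5-methyl-3-(triethylsilyloxy)-5-[6-(trimethylsilyl)hex-1-en-5-yn-2-yl]oxolan-2-one | CC1(C(=C)CCC#C[Si](C)(C)C)C[C@H](O[Si](CC)(CC)CC)C(=O)O1 | intermediate
14 | (3S)-5-methyl-2-methylidene-3-(triethylsilyloxy)-5-[6-(trimethylsilyl)hex-1-en-5-yn-2-yl]oxolane | CC1(C(=C)CCC#C[Si](C)(C)C)C[C@H](O[Si](CC)(CC)CC)C(=C)O1 | intermediate
15 | (2S)-4-methyl-2-(triethylsilyloxy)-5-[4-(trimethylsilyl)but-3-yn-1-yl]cyclohept-4-en-1-one | CC1=C(CCC#C[Si](C)(C)C)CCC(=O)[C@@H](O[Si](CC)(CC)CC)C1 | intermediate
16 | potassium (7S)-5-methyl-7-(triethylsilyloxy)-4-[4-(trimethylsilyl)but-3-yn-1-yl]cyclohepta-1,4-dien-1-olate | CC1=C(CCC#C[Si](C)(C)C)CC=C([O-])[C@@H](O[Si](CC)(CC)CC)C1.[K+] | intermediate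
17 | (7S)-5-methyl-7-(triethylsilyloxy)-4-[4-(trimethylsilyl)but-3-yn-1-yl]cyclohepta-1,4-dien-1-yl trifluoromethanesulfonate | CC1=C(CCC#C[Si](C)(C)C)CC=C(OS(=O)(=O)C(F)(F)F)[C@@H](O[Si](CC)(CC)CC)C1 | intermediate
18 | methyl (7S)-5-methyl-7-(triethylsilyloxy)-4-[4-(trimethylsilyl)but-3-yn-1-yl]cyclohepta-1,4-diene-1-carboxylate | CC1=C(CCC#C[Si](C)(C)C)CC=C(C(=O)OC)[C@@H](O[Si](CC)(CC)CC)C1 | intermediate
19 | methyl (7S)-4-(but-3-yn-1-yl)-5-methyl-7-(triethylsilyloxy)cyclohepta-1,4-diene-1-carboxylate | CC1=C(CCC#C)CC=C(C(=O)OC)[C@@H](O[Si](CC)(CC)CC)C1 | intermediate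
20 | dilithium acetylide-trienolate of 19 | CC1=C(CCC#C[Li])C=CC(=C(OC)O[Li])[C@@H](O[Si](CC)(CC)CC)C1 | intermediate
21 | methyl (1R,7S)-4-(but-3-yn-1-yl)-5-methyl-7-(triethylsilyloxy)cyclohepta-2,4-diene-1-carboxylate (ester cis to silyloxy) | CC1=C(CCC#C)C=C[C@@H](C(=O)OC)[C@@H](O[Si](CC)(CC)CC)C1 | intermediate
22 | methyl (5S,8S)-8-(triethylsilyloxy)-12,13-dinorguaia-1(10),4(15),6-trien-11-oate (H5 cis to the C8 oxygen) | CC1=C2CCC(=C)[C@@H]2C=C(C(=O)OC)[C@@H](O[Si](CC)(CC)CC)C1 | intermediate
23 | methyl (4S,5R,8S)-8-(triethylsilyloxy)-12,13-dinorguaia-1(10),6-dien-11-oate (H4 cis to H5) | CC1=C2CC[C@H](C)[C@@H]2C=C(C(=O)OC)[C@@H](O[Si](CC)(CC)CC)C1 | intermediate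
24 | methyl (4S,5R,8S)-8-hydroxy-12,13-dinorguaia-1(10),6-dien-11-oate | CC1=C2CC[C@H](C)[C@@H]2C=C(C(=O)OC)[C@@H](O)C1 | intermediate
25 | methyl (4S,5S,7S,8S)-8-hydroxy-12,13-dinorguai-1(10)-en-11-oate (ester trans to hydroxyl) | CC1=C2CC[C@H](C)[C@@H]2C[C@H](C(=O)OC)[C@@H](O)C1 | intermediate
26 | (4S,5S,7S,8S)-guai-1(10)-ene-8,11-diol | CC1=C2CC[C@H](C)[C@@H]2C[C@H](C(C)(C)O)[C@@H](O)C1 | intermediate
27 | p-coumaric acid | OC(=O)/C=C/c1ccc(O)cc1 | starting material
28 | tert-butyldimethylsilyl (E)-3-[4-(tert-butyldimethylsilyloxy)phenyl]prop-2-enoate | CC(C)(C)[Si](C)(C)OC(=O)/C=C/c1ccc(O[Si](C)(C)C(C)(C)C)cc1 | intermediate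
29 | (E)-3-[4-(tert-butyldimethylsilyloxy)phenyl]prop-2-enoic acid | OC(=O)/C=C/c1ccc(O[Si](C)(C)C(C)(C)C)cc1 | intermediate
30 | (E)-3-[4-(tert-butyldimethylsilyloxy)phenyl]prop-2-enoic 2,4,6-trichlorobenzoic anhydride | O=C(/C=C/c1ccc(O[Si](C)(C)C(C)(C)C)cc1)OC(=O)c1c(Cl)cc(Cl)cc1Cl | intermediate
31 | (4S,5S,7S,8S)-11-hydroxyguai-1(10)-en-8-yl (E)-3-[4-(tert-butyldimethylsilyloxy)phenyl]prop-2-enoate | CC1=C2CC[C@H](C)[C@@H]2C[C@H](C(C)(C)O)[C@@H](OC(=O)/C=C/c2ccc(O[Si](C)(C)C(C)(C)C)cc2)C1 | intermediate
32 | (4S,5S,7S,8S)-11-hydroxyguai-1(10)-en-8-yl (E)-3-(4-hydroxyphenyl)prop-2-enoate | CC1=C2CC[C@H](C)[C@@H]2C[C@H](C(C)(C)O)[C@@H](OC(=O)/C=C/c2ccc(O)cc2)C1 | target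

## Step count and least certain steps

Total step count: 19. Longest linear sequence: 17 steps (from 5: steps 2 to 16, 18 and 19); steps 1 and 17 are side branches.

Step 12 (key step). Most likely failure: insertion at the diene terminus C6 (giving a π-allyl and a six-membered ring), alkyne oligomerisation, or hydridopalladium-mediated drift of the skipped diene into conjugation before cyclisation. The reason is that an ene partner that is part of a conjugated diene is electronically biased toward terminal attack and binds palladium hydrides. Fallback: an intramolecular Heck reaction forms the same bond with the same stereochemical gate. It sets out from 19: bromoboration of the alkyne with B-bromo-9-BBN and protonolysis with AcOH give methyl (7S)-4-(3-bromobut-3-en-1-yl)-5-methyl-7-(triethylsilyloxy)cyclohepta-1,4-diene-1-carboxylate F1. Deconjugative protonation as in step 11 gives methyl (1R,7S)-4-(3-bromobut-3-en-1-yl)-5-methyl-7-(triethylsilyloxy)cyclohepta-2,4-diene-1-carboxylate F2. Oxidative addition to zerovalent palladium (Pd(OAc)2, PPh3, Ag2CO3, MeCN, 70 °C), 5-exo insertion and syn β-hydride elimination of H7 return to the route at 22.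

Step 6. Most likely failure: consumption of the silylalkyne by the titanium methylidene (titanacyclobutene formation), or acid-catalysed migration of the exocyclic enol ether olefin into the ring during isolation. Fallback: a sulfone-based methylenation free of titanium. It sets out from 13: lithiated methyl 1,3-benzothiazol-2-yl sulfone (LiN(SiMe3)2, THF, −78 °C) adds to the lactone to give the hemiketal (3S)-2-[(1,3-benzothiazol-2-ylsulfonyl)methyl]-5-methyl-3-(triethylsilyloxy)-5-[6-(trimethylsilyl)hex-1-en-5-yn-2-yl]oxolan-2-ol F3. DBU then induces Smiles rearrangement and elimination (modified Julia olefination of a lactone), returning to the route at 14.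

Step 11. Most likely failure: protonation at C5 or C10 instead of C7, insufficient facial bias at C7, or β-elimination of silyloxide from the enolate. The first two arise because three termini of the extended enolate compete and the bias rests on one neighbouring substituent. Fallback: protonation of the alkoxide-chelated dianion, as in alkylations of β-hydroxy ester dianions, which cannot eliminate and shifts the control element from sterics to a lithium chelate. It sets out from 19: HF·pyridine gives methyl (7S)-4-(but-3-yn-1-yl)-7-hydroxy-5-methylcyclohepta-1,4-diene-1-carboxylate F4. LiN(i-Pr)2 (3.3 equiv) in THF–DMPU, then AcOH at −78 °C, gives methyl (1R,7S)-4-(but-3-yn-1-yl)-7-hydroxy-5-methylcyclohepta-2,4-diene-1-carboxylate F5. Silylation (TESCl, imidazole) returns to the route at 21.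

Step 4. Most likely failure: competing attack of the organometallic on the dioxolanone carbonyl, or incomplete translactonisation. Fallback: lower the electrophilicity of the second carbonyl. It sets out from 8: methanolysis (MeOH, TsOH cat.) gives methyl (S)-2-hydroxy-4-oxopentanoate F6, and silylation (TESCl, imidazole) gives methyl (S)-4-oxo-2-(triethylsilyloxy)pentanoate F7. Addition of 10 to the ketone and lactonisation of the alkoxide onto the methyl ester return to the route at 13, already silylated.

Step 13. Most likely failure: hydrogen delivery to the wrong face of C4, or rhodium hydride migration of the exocyclic olefin into the ring; the facial bias rests only on the difference between H5 and C6. Fallback: hydroboration with a bulky borane and deoxygenation. It sets out from 22: 9-BBN, then NaBO3, give methyl (4S,5S,8S)-15-hydroxy-8-(triethylsilyloxy)-12,13-dinorguaia-1(10),6-dien-11-oate F8. I2, PPh3 and imidazole give the 15-iodo compound F9. Radical reduction (Bu3SnH, AIBN) returns to the route at 23.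

Step 15. Most likely failure: over-reduction of the tetrasubstituted C1=C10 olefin, which is homoallylic to the directing hydroxyl, or slow reduction of the electron-poor enoate. Fallback: conjugate reduction and thermodynamic equilibration. It sets out from 24: [(Ph3P)CuH]6 (cat.) with a silane gives 25 together with its C7 epimer methyl (4S,5S,7R,8S)-8-hydroxy-12,13-dinorguai-1(10)-en-11-oate F10. NaOMe in MeOH should equilibrate the mixture toward the trans isomer, returning to the route at 25.

## Further compounds

F1 | step 12 | methyl (7S)-4-(3-bromobut-3-en-1-yl)-5-methyl-7-(triethylsilyloxy)cyclohepta-1,4-diene-1-carboxylate | CC1=C(CCC(Br)=C)CC=C(C(=O)OC)[C@@H](O[Si](CC)(CC)CC)C1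
F2 | step 12 | methyl (1R,7S)-4-(3-bromobut-3-en-1-yl)-5-methyl-7-(triethylsilyloxy)cyclohepta-2,4-diene-1-carboxylate | CC1=C(CCC(Br)=C)C=C[C@@H](C(=O)OC)[C@@H](O[Si](CC)(CC)CC)C1
F3 | step 6 | (3S)-2-[(1,3-benzothiazol-2-ylsulfonyl)methyl]-5-methyl-3-(triethylsilyloxy)-5-[6-(trimethylsilyl)hex-1-en-5-yn-2-yl]oxolan-2-ol | CC1(C(=C)CCC#C[Si](C)(C)C)C[C@H](O[Si](CC)(CC)CC)C(O)(CS(=O)(=O)c2nc3ccccc3s2)O1
F4 | step 11 | methyl (7S)-4-(but-3-yn-1-yl)-7-hydroxy-5-methylcyclohepta-1,4-diene-1-carboxylate | CC1=C(CCC#C)CC=C(C(=O)OC)[C@@H](O)C1
F5 | step 11 | methyl (1R,7S)-4-(but-3-yn-1-yl)-7-hydroxy-5-methylcyclohepta-2,4-diene-1-carboxylate | CC1=C(CCC#C)C=C[C@@H](C(=O)OC)[C@@H](O)C1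
F6 | step 4 | methyl (S)-2-hydroxy-4-oxopentanoate | CC(=O)C[C@H](O)C(=O)OC
F7 | step 4 | methyl (S)-4-oxo-2-(triethylsilyloxy)pentanoate | CC(=O)C[C@H](O[Si](CC)(CC)CC)C(=O)OC
F8 | step 13 | methyl (4S,5S,8S)-15-hydroxy-8-(triethylsilyloxy)-12,13-dinorguaia-1(10),6-dien-11-oate | CC1=C2CC[C@H](CO)[C@@H]2C=C(C(=O)OC)[C@@H](O[Si](CC)(CC)CC)C1
F9 | step 13 | methyl 15-iodo-8-(triethylsilyloxy)-12,13-dinorguaia-1(10),6-dien-11-oate (same configuration as F8) | CC1=C2CC[C@H](CI)[C@@H]2C=C(C(=O)OC)[C@@H](O[Si](CC)(CC)CC)C1
F10 | step 15 | methyl (4S,5S,7R,8S)-8-hydroxy-12,13-dinorguai-1(10)-en-11-oate | CC1=C2CC[C@H](C)[C@@H]2C[C@@H](C(=O)OC)[C@@H](O)C1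
A1 | alternative 1 | (Z)-3-[3-methyl-2-(3-methylbut-2-en-1-yl)cyclopentylidene]butanal, ene precursor | C/C(CC=O)=C1\CC[C@H](C)[C@@H]1CC=C(C)C
A2 | alternative 1 | guaia-1(10),11-dien-8-ol | CC1=C2CC[C@H](C)[C@@H]2C[C@H](C(C)=C)[C@@H](O)C1
A3 | alternative 2 | open-chain dienyne bis-silyl ether | C#C[C@H]([C@@H](C)C=C)C[C@H](C(C)(C)O[Si](CC)(CC)CC)[C@@H](O[Si](C)(C)C(C)(C)C)CC(C)=C
A4 | alternative 2 | guaia-1(10),2-diene-8,11-diol bis-silyl ether | CC1=C2C=C[C@H](C)[C@@H]2C[C@H](C(C)(C)O[Si](CC)(CC)CC)[C@@H](O[Si](C)(C)C(C)(C)C)C1
A5 | alternative 3 | open-chain alkynal | O=CC[C@H](C)[C@H](C=C)C#CC[C@H](O[Si](C)(C)C(C)(C)C)C(=C)C(C)(C)O[Si](CC)(CC)CC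
A6 | alternative 3 | 2-alkylidenecyclopentanol with tetrasubstituted olefin | C/C(C[C@H](O[Si](C)(C)C(C)(C)C)C(=C)C(C)(C)O[Si](CC)(CC)CC)=C1\[C@@H](O)C[C@H](C)[C@@H]1C=C
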